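All runs are calculated with constants of no real substance; the scatter is artificial.

If the incoming ligand is treated as constant, the bench rule (pseudo-first-order) gives each exchange one rate, and the starting complex falls along a single exponential.

| flask | starting complex | incoming ligand | remark | time |
|---|---|---|---|---|
| Friday's | 0.13 M | 0.41 M | run made earlier |  |
| Thursday's | 0.13 M | 0.37 M | run made earlier |  |
| Tuesday's | 0.13 M | 0.45 M | run made earlier |  |
| delta | 0.13 M | 0.325 M |  | 4.0 h |
| epsilon | 0.13 M | 0.390 M |  | 4.0 h |
| eta | 0.13 M | 0.520 M |  | 4.0 h |

| run | time / h | complex with one exchanged / % | complex with two exchanged / % |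
|---|---|---|---|
| Friday's | 0.333 | 55.8 | 13.6 |
| Friday's | 1.00 | 36.5 | 36.9 |
| Friday's | 2.00 | 21.9 | 53.6 |
| Friday's | 3.00 | 17.1 | 64.2 |
| Friday's | 4.00 | 13.7 | 72.7 |
| Thursday's | 0.333 | 56.2 | 12.9 |
| Thursday's | 0.667 | 43.8 | 21.1 |
| Thursday's | 1.00 | 37.9 | 31.4 |
| Thursday's | 2.00 | 24.8 | 48.4 |
| Thursday's | 4.00 | 15.0 | 63.4 |
| Tuesday's | 0.833 | 39.8 | 34.4 |
| Tuesday's | 1.50 | 25.5 | 50.8 |
| Tuesday's | 2.50 | 16.0 | 63.7 |
| Tuesday's | 3.00 | 14.9 | 67.3 |
| Tuesday's | 4.00 | 10.8 | 76.6 |

(each reading ± 1 percentage point)

1. complex with one exchanged at the end, in percent of the starting complex charged, for each flask in turn (delta, epsilon, eta)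

- what was read earlier has a scatter of 1 percentage point, one standard deviation

Thursday's run does not follow that rule: the starting complex, taken by difference, stands at 30.9% after 0.333 h and still at 21.6% after 4.00 h. The border lies in a ratio of charges. Two exchanges on every complex take two incoming ligands, and the charge of incoming ligand covers that demand by a factor of 1.25 in delta and 2.00 in eta. In Thursday's run at 4.00 h, counting one leaving ligand per exchange, the readings give c(leaving ligand) as 0.184 M and c(incoming ligand) as 0.186 M, about half of its charge.

So follow one complex not yet exchanged twice. At the fork it goes forward on meeting incoming ligand and back on meeting leaving ligand. Once these two hops balance, its chance of standing as complex with one exchanged is K·c(incoming ligand) / (K·c(incoming ligand) + c(leaving ligand)), where the hop constant K is c(complex with one exchanged)·c(leaving ligand) / (c(starting complex)·c(incoming ligand)). Thursday's last reading gives 0.690. It is only a reading: Friday's last gives 1.03.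

My own reckoning covers epsilon, whose charge lies midway between those two runs. Their mean gives 68.1% complex with two exchanged and 14.3% with one, hence 0.196 M leaving ligand, 0.194 M incoming ligand and a chance of 0.407. The unfinished part of epsilon then holds 13.0% complex with one exchanged by this reckoning. The forecast says 15.7%, 13.8% and 7.4% for delta, epsilon and eta, its epsilon value standing higher than this reckoning's, and holds that “The second step looks slow and effectively irreversible”. A run in which the forecast's K of 0.68 moved with the charge, beyond the scatter of the readings, could prove the forecast wrong.

Delta, epsilon and eta give 16.1%, 13.2% and 8.20%, so the forecast stands.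

    starting complex + incoming ligand ⇌ leaving ligand + complex with one exchanged (K = 0.710, k = 0.932 M⁻¹ min⁻¹)
    complex with one exchanged + incoming ligand ⇌ leaving ligand + complex with two exchanged (K = 39.4, k = 0.0414 M⁻¹ min⁻¹)

In epsilon, the backward turnover of the first step is 94% of the forward one. With Thursday's K, the end state of epsilon gives a chance of 0.410. In eta, the chance is 0.473, and the unfinished 17.2% then yields 8.13%, where eta stands at 8.20%.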